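In the zeta flask, target falls after its peak. The question is how fast it falls, told as the fraction left rather than the amount lost.

the same everywhere: temperature 25 °C
- zeta: starting material 0.80 M; second substrate 0.80 M; reagent 0.76 M; free catalyst 8 mM; the very flask that is asked about, followed so far
- epsilon: starting material 1.2 M; second substrate 0.80 M; reagent 0.76 M; free catalyst 8 mM; run made earlier
- flask: starting material 0.80 M; second substrate 0.800 M; reagent 0.760 M; free catalyst 8.0 mM; time 8.0 min

| zeta: time / min | zeta: target / % | epsilon: time / min | epsilon: target / % |
|---|---|---|---|
| 0.500 | 45.5 | 0.417 | 32.6 |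
| 1.50 | 56.5 | 1.00 | 43.8 |
| 3.00 | 54.5 | 2.00 | 45.0 |
| 4.00 | 54.2 | 3.00 | 42.4 |
| 6.00 | 50.1 | 4.00 | 40.8 |
| 8.00 | 50.0 | 6.00 | 40.6 |

(scatter of a reading: 1 percentage point)

- violet: at 8.0 min add reagent, 50.0 % of the amount charged, then wait 4.0 min
- grey: at 8.0 min add free catalyst, 100 % of the amount charged, then wait 4.0 min
- blue: at 8.0 min raise the temperature by 15 K, then wait 4.0 min
- amber: change nothing and wait 4.0 min more
- ochre: at 8.0 min take out 90 % of the target then present, then wait 4.0 min

- what is taken out of target is counted as made
- steps thought possible: starting material + free catalyst <-> catalyst intermediate A; reagent + catalyst intermediate A <-> free catalyst + target; second substrate + free catalyst <-> catalyst intermediate B; reagent + catalyst intermediate B -> free catalyst + second product; 2 reagent -> homo dimer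
- additions bring no volume worth counting
- the earlier runs do not show what temperature does; that part of a forecast is a guess

* target, in percent of the starting material first charged, at 8.0 min
* what to do for the largest gain in target; "none" if nothing gains more than 2 percentage points (violet / grey / blue / amber / ochre / none)
* target present, with what was taken out counted in, in percent of the starting material first charged, after violet
* target present, with what was taken out counted in, in percent of the starting material first charged, after ochre

Take target in the zeta flask after its peak as a first-order loss: each minute keeps the same fraction, and the cost of a wait is c(target) times one minus that fraction over the wait. The readings of the rise do not enter this reckoning. That leaves two numbers to judge. One point of error in the level of target moves the cost of 4.0 min by 0.067 percentage points. One point of error in a late reading moves the slope by 0.00400 min⁻¹, and so the cost by 0.8 points. The slope therefore matters more than the level.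

The readings at 3.00 min and 8.00 min give the leak constant, the fraction lost per minute in logarithmic measure, 0.0172 min⁻¹. The epsilon run reads 0.0257 min⁻¹, with the same scatter per reading. My own reckoning takes 50.0 % for now, so amber costs 3.3 points. Ochre takes out 90 % of target and the remainder goes on leaking, which in this reckoning gives 49.7 %.

The forecast gives 50 % (48.8 % to 51.2 %) for now and names violet as best. It puts violet at 70 % (62 % to 77 %) and ochre at 50.5 % (48.5 % to 53.5 %), reading the curve as “reagent being used up, not target being destroyed”.

    starting material + free catalyst ⇌ catalyst intermediate A (K = 0.940 M⁻¹, k = 36.0 M⁻¹ s⁻¹, Ea = 53.0 kJ mol⁻¹, ΔH = −15.0 kJ mol⁻¹)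
    reagent + catalyst intermediate A ⇌ free catalyst + target (K = 27.0, k = 12.0 M⁻¹ s⁻¹, Ea = 51.0 kJ mol⁻¹, ΔH = −49.0 kJ mol⁻¹)
    second substrate + free catalyst ⇌ catalyst intermediate B (K = 30.0 M⁻¹, k = 1.10 M⁻¹ s⁻¹, Ea = 61.0 kJ mol⁻¹, ΔH = −33.0 kJ mol⁻¹)
    reagent + catalyst intermediate B → free catalyst + second product (k = 5.00 M⁻¹ s⁻¹, Ea = 41.0 kJ mol⁻¹)
    2 reagent → homo dimer (k = 8.50 × 10⁻⁴ M⁻¹ s⁻¹, Ea = 59.0 kJ mol⁻¹)
    (constants at 25 °C)

The zeta flask holds 49.7 % at 8.0 min. Violet is best, gaining 11 points to reach 61.1 %, below the forecast's range, and ochre ends at 49.5 %. Amber loses 3.6 points against the 3.3 points reckoned, and the leak constant carried to the same flask read at 30 min gives 34.0 %, where it holds 31.8 %. By this step alone at 8.00 min, reagent + catalyst intermediate A and free catalyst + target relax, both ways together, with a half-life of 0.0518 min, short against 8.0 min. Second substrate, by the forward rate of its step into catalyst intermediate B alone at 8.00 min, has a far longer half-life of 14 min.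

The numbers in the tables are calculated with made-up constants; the scatter is artificial.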